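**Retrosynthetic overview**
1. The 30-membered macrodiolide is opened at the C14–O lactone bond (last ring closure) and at the C14'–O ester. The north E,E-diene is cut at C5=C6, which is made by HWE of an oxazolylmethyl phosphonate with an epoxy-enal.
2. Key disconnection: the C9–C10 bond of the cis-epoxide, which joins two oxygen-bearing acceptor carbons. Allyl chloride is deprotonated at its C–Cl carbon, held as the (Z)-γ-chloroallylborane and added to 4,4-dimethoxybut-2-enal. Closing the chlorohydrin gives the epoxide, so one C–C bond formation sets both epoxide stereocentres and the cis geometry.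
3. C11=C12 comes from Z-selective cross-metathesis of the vinyl epoxide with a homoallylic alcohol. Both side chains come from one aldehyde (Kiyooka aldol) by reagent-controlled allyl- or allenylboration (14S versus 14'R).
4. The all-Z triene is carried as a (Z)-enediyne, built from cis-1,2-dichloroethene by two Sonogashira couplings. Zn semi-reduction is done before the epoxide enters, so the epoxide never meets palladium and the triene never meets ruthenium.
5. Ring order: oxirane (step 6), then the south oxazole (Hantzsch, step 14; the north oxazole is bought), then the macrocycle (step 22).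

**Assumption:** the SMILES is taken literally and disorazole numbering is used (C1 carboxyl, C5 on oxazole C2, C14 acyloxy carbon, C16 carbinol; primes for the methoxy half).
- Epoxide half: cis-epoxide 9S,10R; 5E,7E,11Z; 14S,16S (anti).
- Methoxy half: 6'R; 7'Z,9'Z,11'Z; 14'R,16'S (syn).

**Handling:** from the epoxy-enal stage on, nothing is heated above 35 °C, because a cis-divinyl oxirane rearranges to a dihydrooxepine on heating. Polyenes are kept in the dark, and silica is deactivated with Et3N.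

Step 1
Reactants: 1 (E)-crotonaldehyde; 2 1-methoxy-2-methyl-1-(trimethylsilyloxy)prop-1-ene
Product: 3 methyl (3S,4E)-3-hydroxy-2,2-dimethylhex-4-enoate
Conditions: N-Ts-D-valine (1.1 equiv), BH3·THF (1.0 equiv), CH2Cl2, 0 °C to rt; then 1 and 2, −78 °C, 4 h; pH 7 buffer, then 1 M HCl/THF
Reagents that add atoms: none
Why: Kiyooka variant of the Mukaiyama aldol, in which the D-valine-derived oxazaborolidinone binds the enal and shields one face, so the silyl ketene acetal sets the (S)-carbinol that becomes both C16 and C16'.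

Step 2
Reactants: 3 methyl (3S,4E)-3-hydroxy-2,2-dimethylhex-4-enoate
Product: 4 methyl (3S,4E)-2,2-dimethyl-3-(triethylsilyloxy)hex-4-enoate
Conditions: Et3SiOTf, 2,6-lutidine, CH2Cl2, −78 to 0 °C
Reagents that add atoms: triethylsilyl trifluoromethanesulfonate, CC[Si](CC)(CC)OS(=O)(=O)C(F)(F)F
Why: Silyl ether formation with the triflate overcomes the neopentyl hindrance, and TES can be removed at the end with buffered fluoride without harming the epoxide, esters or polyenes.

Step 3
Reactants: 4 methyl (3S,4E)-2,2-dimethyl-3-(triethylsilyloxy)hex-4-enoate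
Product: 5 (3S,4E)-2,2-dimethyl-3-(triethylsilyloxy)hex-4-enal
Conditions: i-Bu2AlH (1.1 equiv), CH2Cl2, −78 °C; MeOH, aq KNaC4H4O6
Reagents that add atoms: none
Why: Partial ester reduction works because the aluminium hemiacetal of this neopentyl ester persists at −78 °C and collapses to the aldehyde only on work-up, and the quaternary α-carbon rules out epimerisation.

Step 4
Reactants: 5 (3S,4E)-2,2-dimethyl-3-(triethylsilyloxy)hex-4-enal; 6 allylmagnesium bromide
Product: 8 (4S,6S,7E)-5,5-dimethyl-6-(triethylsilyloxy)nona-1,7-dien-4-ol, via B-allyldiisopinocampheylborane 7 (not isolated)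
Conditions: (−)-Ipc2BOMe (from (+)-α-pinene), 6, Et2O, 0 °C, filter; 5, −100 to −78 °C; HOCH2CH2NH2 work-up
Reagents that add atoms: none
Why: Brown asymmetric allylboration through a chair Zimmerman–Traxler transition state, in which the (+)-α-pinene-derived borane attacks the Si face and sets 14S (1,3-anti to C16) under reagent control.

Step 5
Reactants: 9 (2E)-4,4-dimethoxybut-2-enal; 10 allyl chloride
Product: 12 (2E,4S,5S)-5-chloro-1,1-dimethoxyhepta-2,6-dien-4-ol, via (Z)-γ-chloroallyldiisopinocampheylborane 11 (not isolated)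
Conditions: 10 (1.6 equiv), (+)-Ipc2BOMe (1.4 equiv, from (−)-α-pinene), LiN(c-C6H11)2 (1.6 equiv), Et2O, −95 °C, 1 h; BF3·OEt2 (2.9 equiv); 9 (1.0 equiv), −95 °C, 4 h; HOCH2CH2NH2 work-up
Reagents that add atoms: none
Why: Key step, an asymmetric γ-chloroallylboration: deprotonation turns the normally electrophilic C–Cl carbon of allyl chloride into an α-chloroallyl carbanion equivalent (stored as the (Z)-γ-chloroallylborane after a 1,3-boratropic shift) that attacks the equally electrophilic aldehyde carbon through a chair transition state, so C9–C10 joins two acceptor carbons, the Z-borane geometry gives the syn-chlorohydrin, the (−)-α-pinene-derived ligands direct Re-face attack (9S,10S), and BF3 is fully consumed by methoxide and amine so the acetal survives.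

Step 6
Reactants: 12 (2E,4S,5S)-5-chloro-1,1-dimethoxyhepta-2,6-dien-4-ol
Product: 14 (2E)-3-[(2S,3R)-3-ethenyloxiran-2-yl]prop-2-enal, via chlorohydrin enal 13 (not isolated)
Conditions: Amberlyst-15, acetone/H2O (20:1), rt, 10 min, filter, concentrate cold; then DBU (1.1 equiv), CH2Cl2, 0 °C
Reagents that add atoms: water, O
Why: The acetal is hydrolysed while the oxirane is still masked as the acid-stable chlorohydrin, and the following base-induced 3-exo-tet (Williamson-type) closure retains C9 and inverts C10 (S to R), so the syn-chlorohydrin gives only the cis-epoxide.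

Step 7
Reactants: 8 (4S,6S,7E)-5,5-dimethyl-6-(triethylsilyloxy)nona-1,7-dien-4-ol; 14 (2E)-3-[(2S,3R)-3-ethenyloxiran-2-yl]prop-2-enal
Product: 15 (2E)-3-{(2S,3R)-3-[(1Z,4S,6S,7E)-4-hydroxy-5,5-dimethyl-6-(triethylsilyloxy)nona-1,7-dien-1-yl]oxiran-2-yl}prop-2-enal
Conditions: 14 (3 equiv), Ru(NO3)(=CH-C6H4-2-OiPr)[C,C-chelating 1-adamantyl-3-(2,6-diisopropylphenyl)imidazolidin-2-ylidene] (C35H47N3O4Ru, 5 mol %), THF (0.5 M), 35 °C, static vacuum, 8 h
Reagents that add atoms: none
Why: Z-selective olefin cross-metathesis, in which the side-bound metallacyclobutane under the bulky N-aryl group forces both substituents to one side (11Z) and the cyclometalated catalyst engages only the two terminal alkenes, leaving the E-propenyl and the electron-poor enal double bonds untouched.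

Step 8
Reactants: 5 (3S,4E)-2,2-dimethyl-3-(triethylsilyloxy)hex-4-enal; 16 allenylboronic acid pinacol ester
Product: 17 (4R,6S,7E)-5,5-dimethyl-6-(triethylsilyloxy)non-7-en-1-yn-4-ol
Conditions: 16 (1.5 equiv), (R)-TRIP phosphoric acid (10 mol %), 4 Å MS, toluene, 0 °C to rt, 72 h; aq NaHCO3
Reagents that add atoms: none
Why: Chiral-phosphoric-acid-catalysed allenylboration (asymmetric propargylation) through a closed SE2' transition state, in which the catalyst hydrogen-bonds to a boronate oxygen and the formyl hydrogen and opens the Re face, setting 14'R (1,3-syn to C16') under catalyst control.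

Step 9
Reactants: 17 (4R,6S,7E)-5,5-dimethyl-6-(triethylsilyloxy)non-7-en-1-yn-4-ol; 18 (Z)-1,2-dichloroethene
Product: 19 (1Z,6R,8S,9E)-1-chloro-7,7-dimethyl-8-(triethylsilyloxy)undeca-1,9-dien-3-yn-6-ol
Conditions: 18 (5 equiv), Pd(PPh3)4 (5 mol %), CuI (10 mol %), n-BuNH2 (2 equiv), Et2O, rt
Reagents that add atoms: none
Why: Sonogashira mono-coupling with excess dichloroethene proceeds with retention of alkene geometry, so the central 9'Z double bond is bought rather than made.

Step 10
Reactants: 20 bis(trimethylsilyl)acetylene; 21 methyl malonyl chloride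
Product: 22 methyl 3-oxo-5-(trimethylsilyl)pent-4-ynoate
Conditions: AlCl3 (2 equiv), CH2Cl2, 0 °C; ice/1 M HCl
Reagents that add atoms: none
Why: Friedel–Crafts-type acylative ipso-desilylation of the bis-silyl alkyne gives the silyl ynone in one step, and the second silyl group blocks double acylation.

Step 11
Reactants: 22 methyl 3-oxo-5-(trimethylsilyl)pent-4-ynoate
Product: 23 methyl (3R)-3-hydroxy-5-(trimethylsilyl)pent-4-ynoate
Conditions: RuCl(p-cymene)[(R,R)-TsDPEN] (1 mol %), HCO2H/Et3N (5:2), rt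
Reagents that add atoms: none
Why: Noyori asymmetric transfer hydrogenation reduces only the C=O of ynones, and with the alkyne taking the π-substituent position the (R,R)-catalyst delivers the (R)-propargylic alcohol that becomes C6'.

Step 12
Reactants: 23 methyl (3R)-3-hydroxy-5-(trimethylsilyl)pent-4-ynoate
Product: 24 methyl (3R)-3-methoxy-5-(trimethylsilyl)pent-4-ynoate
Conditions: Me3OBF4, 1,8-bis(dimethylamino)naphthalene, CH2Cl2, rt
Reagents that add atoms: trimethyloxonium tetrafluoroborate, C[O+](C)C.F[B-](F)(F)F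
Why: O-methylation with Meerwein salt and a non-nucleophilic proton scavenger avoids an alkoxide, so neither retro-aldol cleavage nor β-elimination can erode the stereocentre.

Step 13
Reactants: 24 methyl (3R)-3-methoxy-5-(trimethylsilyl)pent-4-ynoate
Product: 25 (3R)-3-methoxypent-4-ynamide
Conditions: NH3 (7 M in MeOH), sealed flask, rt, 48 h
Reagents that add atoms: ammonia, N
Why: Ester ammonolysis gives the primary amide, and the same basic methanol protodesilylates the alkyne, which saves a separate deprotection.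

Step 14
Reactants: 25 (3R)-3-methoxypent-4-ynamide; 26 ethyl bromopyruvate
Product: 28 ethyl 2-[(2R)-2-methoxybut-3-yn-1-yl]-1,3-oxazole-4-carboxylate, via hydroxyoxazoline 27 (not isolated)
Conditions: 26 (3 equiv), NaHCO3 (8 equiv), THF, 60 °C, 16 h, filter; then (CF3CO)2O, pyridine, THF, 0 °C
Reagents that add atoms: none
Why: Hantzsch oxazole synthesis in its two-stage form (O-alkylation and cyclisation, then trifluoroacetylation and elimination) builds the south oxazole under conditions known not to racemise neighbouring stereocentres.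

Step 15
Reactants: 19 (1Z,6R,8S,9E)-1-chloro-7,7-dimethyl-8-(triethylsilyloxy)undeca-1,9-dien-3-yn-6-ol; 28 ethyl 2-[(2R)-2-methoxybut-3-yn-1-yl]-1,3-oxazole-4-carboxylate
Product: 29 ethyl 2-[(2R,5Z,10R,12S,13E)-10-hydroxy-2-methoxy-11,11-dimethyl-12-(triethylsilyloxy)pentadeca-5,13-diene-3,7-diyn-1-yl]-1,3-oxazole-4-carboxylate
Conditions: Pd(PPh3)4 (5 mol %), CuI (10 mol %), piperidine (3 equiv), degassed THF, rt
Reagents that add atoms: none
Why: A second Sonogashira coupling works because the chloroenyne is an activated vinyl chloride that couples at room temperature with retention, giving an acyclic (Z)-enediyne that is thermally stable.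

Step 16
Reactants: 29 ethyl 2-[(2R,5Z,10R,12S,13E)-10-hydroxy-2-methoxy-11,11-dimethyl-12-(triethylsilyloxy)pentadeca-5,13-diene-3,7-diyn-1-yl]-1,3-oxazole-4-carboxylate
Product: 30 ethyl 2-[(2R,3Z,5Z,7Z,10R,12S,13E)-10-hydroxy-2-methoxy-11,11-dimethyl-12-(triethylsilyloxy)pentadeca-3,5,7,13-tetraen-1-yl]-1,3-oxazole-4-carboxylate
Conditions: Zn dust activated with Cu(OAc)2·H2O then AgNO3, MeOH/H2O (1:1), 30 °C, dark, 16 h
Reagents that add atoms: none
Why: Boland reduction adds hydrogen cis to conjugated triple bonds only and does not over-reduce, so both alkynes become Z-alkenes and the 7'Z,9'Z,11'Z triene appears before any epoxide is present.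

Step 17
Reactants: 31 methyl 2-(chloromethyl)-1,3-oxazole-4-carboxylate; 32 triethyl phosphite
Product: 33 methyl 2-(diethoxyphosphorylmethyl)-1,3-oxazole-4-carboxylate
Conditions: 32 (neat, 3 equiv), NaI (10 mol %), 130 °C
Reagents that add atoms: none
Why: Michaelis–Arbuzov reaction of the benzylic-type chloride, with iodide catalysis speeding up the SN2 step.

Step 18
Reactants: 33 methyl 2-(diethoxyphosphorylmethyl)-1,3-oxazole-4-carboxylate
Product: 34 2-(diethoxyphosphorylmethyl)-1,3-oxazole-4-carboxylic acid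
Conditions: LiOH·H2O (1.1 equiv), THF/H2O, 0 °C; 1 M HCl
Reagents that add atoms: lithium hydroxide, [Li+].[OH-]
Why: Saponification is selective because the carboxylic methyl ester is far more reactive than the phosphonate ethyl esters at 0 °C.

Step 19
Reactants: 30 ethyl 2-[(2R,3Z,5Z,7Z,10R,12S,13E)-10-hydroxy-2-methoxy-11,11-dimethyl-12-(triethylsilyloxy)pentadeca-3,5,7,13-tetraen-1-yl]-1,3-oxazole-4-carboxylate; 34 2-(diethoxyphosphorylmethyl)-1,3-oxazole-4-carboxylic acid
Product: 36 ethyl 2-[(2R,3Z,5Z,7Z,10R,12S,13E)-10-{[2-(diethoxyphosphorylmethyl)-1,3-oxazol-4-yl]carbonyloxy}-2-methoxy-11,11-dimethyl-12-(triethylsilyloxy)pentadeca-3,5,7,13-tetraen-1-yl]-1,3-oxazole-4-carboxylate, via mixed anhydride 35 (not isolated)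
Conditions: 34 (1.5 equiv), 2,4,6-Cl3C6H2COCl, Et3N, toluene, rt; then 30, DMAP, rt
Reagents that add atoms: none
Why: Yamaguchi esterification acylates the only free hydroxyl (the hindered C14'–OH) with retention, and because 34 carries no hydroxyl no extra protecting group is needed.

Step 20
Reactants: 36 phosphonate ester from step 19; 15 (2E)-3-{(2S,3R)-3-[(1Z,4S,6S,7E)-4-hydroxy-5,5-dimethyl-6-(triethylsilyloxy)nona-1,7-dien-1-yl]oxiran-2-yl}prop-2-enal
Product: 38 seco ethyl ester (36 with the CH2P(O)(OEt)2 group replaced by the (1E,3E)-4-{(2S,3R)-3-[(1Z,4S,6S,7E)-4-hydroxy-5,5-dimethyl-6-(triethylsilyloxy)nona-1,7-dien-1-yl]oxiran-2-yl}buta-1,3-dien-1-yl group), via lithiated phosphonate 37 (not isolated)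
Conditions: LiN(SiMe3)2 (0.98 equiv), THF, −78 °C, 30 min; then 15 (1.1 equiv), −78 to −20 °C
Reagents that add atoms: none
Why: Horner–Wadsworth–Emmons olefination with the preformed heteroaryl-stabilised phosphonate anion gives the new 5E alkene, no free base remains to open the γ,δ-epoxy enal, and the anion is too weak a base to deprotonate the free C14–OH.

Step 21
Reactants: 38 seco ethyl ester
Product: 39 seco acid (38 with CO2H in place of CO2Et)
Conditions: LiOH (5 equiv), THF/H2O (3:1), 0 °C to rt; aq NaH2PO4 to pH 5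
Reagents that add atoms: lithium hydroxide, [Li+].[OH-]
Why: Chemoselective saponification cleaves the unhindered ethyl ester while the internal ester of the neopentyl secondary C14'-alcohol is sterically protected, and the epoxide tolerates hydroxide and the pH 5 work-up.

Step 22
Reactants: 39 seco acid
Product: 41 16,16'-bis(triethylsilyl) ether of the target macrodiolide, via mixed anhydride 40 (not isolated)
Conditions: 2,4,6-Cl3C6H2COCl, Et3N, THF, rt; then syringe pump into DMAP, toluene (0.5 mM), rt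
Reagents that add atoms: none
Why: Yamaguchi macrolactonisation at room temperature closes the 30-membered ring on the only free hydroxyl (C14–OH) with retention, which is the ring closure used for this class of oxazole macrodiolides.

Step 23
Reactants: 41 16,16'-bis(triethylsilyl) ether of the target macrodiolide
Product: 42 target CNP0284709.4
Conditions: n-Bu4NF/AcOH (1:1, 6 equiv), THF, 0 °C to rt
Reagents that add atoms: none
Why: Fluoride-induced desilylation buffered with acetic acid stays near neutral, so the vinyl epoxide is not opened, the esters do not migrate to C16–OH and the Z,Z,Z-triene is not isomerised.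

**Compound list**
1 | (E)-crotonaldehyde | C/C=C/C=O | starting material
2 | 1-methoxy-2-methyl-1-(trimethylsilyloxy)prop-1-ene | COC(O[Si](C)(C)C)=C(C)C | starting material
3 | methyl (3S,4E)-3-hydroxy-2,2-dimethylhex-4-enoate | C/C=C/[C@H](O)C(C)(C)C(=O)OC | intermediate
4 | methyl (3S,4E)-2,2-dimethyl-3-(triethylsilyloxy)hex-4-enoate | C/C=C/[C@H](O[Si](CC)(CC)CC)C(C)(C)C(=O)OC | intermediate
5 | (3S,4E)-2,2-dimethyl-3-(triethylsilyloxy)hex-4-enal | C/C=C/[C@H](O[Si](CC)(CC)CC)C(C)(C)C=O | intermediate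
6 | allylmagnesium bromide | C=CC[Mg]Br | starting material
7 | B-allyldiisopinocampheylborane ((+)-α-pinene series) | C=CCB([C@@H]1C[C@@H]2C[C@H]([C@H]1C)C2(C)C)[C@@H]1C[C@@H]2C[C@H]([C@H]1C)C2(C)C | intermediate
8 | (4S,6S,7E)-5,5-dimethyl-6-(triethylsilyloxy)nona-1,7-dien-4-ol | C/C=C/[C@H](O[Si](CC)(CC)CC)C(C)(C)[C@@H](O)CC=C | intermediate
9 | (2E)-4,4-dimethoxybut-2-enal (fumaraldehyde mono(dimethyl acetal)) | COC(OC)/C=C/C=O | starting material
10 | allyl chloride | C=CCCl | starting material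
11 | (Z)-γ-chloroallyldiisopinocampheylborane ((−)-α-pinene series) | Cl/C=C\CB([C@H]1C[C@H]2C[C@@H]([C@@H]1C)C2(C)C)[C@H]1C[C@H]2C[C@@H]([C@@H]1C)C2(C)C | intermediate
12 | (2E,4S,5S)-5-chloro-1,1-dimethoxyhepta-2,6-dien-4-ol | C=C[C@H](Cl)[C@@H](O)/C=C/C(OC)OC | intermediate
13 | (2E,4S,5S)-5-chloro-4-hydroxyhepta-2,6-dienal | C=C[C@H](Cl)[C@@H](O)/C=C/C=O | intermediate
14 | (2E)-3-[(2S,3R)-3-ethenyloxiran-2-yl]prop-2-enal | C=C[C@H]1O[C@H]1/C=C/C=O | intermediate
15 | (2E)-3-{(2S,3R)-3-[(1Z,4S,6S,7E)-4-hydroxy-5,5-dimethyl-6-(triethylsilyloxy)nona-1,7-dien-1-yl]oxiran-2-yl}prop-2-enal | C/C=C/[C@H](O[Si](CC)(CC)CC)C(C)(C)[C@@H](O)C/C=C\[C@H]1O[C@H]1/C=C/C=O | intermediate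
16 | allenylboronic acid pinacol ester | C=C=CB1OC(C)(C)C(C)(C)O1 | starting material
17 | (4R,6S,7E)-5,5-dimethyl-6-(triethylsilyloxy)non-7-en-1-yn-4-ol | C#CC[C@@H](O)C(C)(C)[C@@H](O[Si](CC)(CC)CC)/C=C/C | intermediate
18 | (Z)-1,2-dichloroethene | Cl/C=C\Cl | starting material
19 | (1Z,6R,8S,9E)-1-chloro-7,7-dimethyl-8-(triethylsilyloxy)undeca-1,9-dien-3-yn-6-ol | Cl/C=C\C#CC[C@@H](O)C(C)(C)[C@@H](O[Si](CC)(CC)CC)/C=C/C | intermediate
20 | bis(trimethylsilyl)acetylene | C[Si](C)(C)C#C[Si](C)(C)C | starting material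
21 | methyl malonyl chloride | COC(=O)CC(=O)Cl | starting material
22 | methyl 3-oxo-5-(trimethylsilyl)pent-4-ynoate | COC(=O)CC(=O)C#C[Si](C)(C)C | intermediate
23 | methyl (3R)-3-hydroxy-5-(trimethylsilyl)pent-4-ynoate | COC(=O)C[C@@H](O)C#C[Si](C)(C)C | intermediate
24 | methyl (3R)-3-methoxy-5-(trimethylsilyl)pent-4-ynoate | COC(=O)C[C@@H](OC)C#C[Si](C)(C)C | intermediate
25 | (3R)-3-methoxypent-4-ynamide | NC(=O)C[C@@H](OC)C#C | intermediate
26 | ethyl bromopyruvate | CCOC(=O)C(=O)CBr | starting material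
27 | ethyl 4-hydroxy-2-[(2R)-2-methoxybut-3-yn-1-yl]-4,5-dihydro-1,3-oxazole-4-carboxylate (C4 epimers) | CCOC(=O)C1(O)COC(C[C@@H](OC)C#C)=N1 | intermediate
28 | ethyl 2-[(2R)-2-methoxybut-3-yn-1-yl]-1,3-oxazole-4-carboxylate | CCOC(=O)c1coc(C[C@@H](OC)C#C)n1 | intermediate
29 | ethyl 2-[(2R,5Z,10R,12S,13E)-10-hydroxy-2-methoxy-11,11-dimethyl-12-(triethylsilyloxy)pentadeca-5,13-diene-3,7-diyn-1-yl]-1,3-oxazole-4-carboxylate | CCOC(=O)c1coc(C[C@@H](OC)C#C/C=C\C#CC[C@@H](O)C(C)(C)[C@@H](O[Si](CC)(CC)CC)/C=C/C)n1 | intermediate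
30 | ethyl 2-[(2R,3Z,5Z,7Z,10R,12S,13E)-10-hydroxy-2-methoxy-11,11-dimethyl-12-(triethylsilyloxy)pentadeca-3,5,7,13-tetraen-1-yl]-1,3-oxazole-4-carboxylate | CCOC(=O)c1coc(C[C@@H](OC)/C=C\C=C/C=C\C[C@@H](O)C(C)(C)[C@@H](O[Si](CC)(CC)CC)/C=C/C)n1 | intermediate
31 | methyl 2-(chloromethyl)-1,3-oxazole-4-carboxylate | COC(=O)c1coc(CCl)n1 | starting material
32 | triethyl phosphite | CCOP(OCC)OCC | starting material
33 | methyl 2-(diethoxyphosphorylmethyl)-1,3-oxazole-4-carboxylate | COC(=O)c1coc(CP(=O)(OCC)OCC)n1 | intermediate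
34 | 2-(diethoxyphosphorylmethyl)-1,3-oxazole-4-carboxylic acid | OC(=O)c1coc(CP(=O)(OCC)OCC)n1 | intermediate
35 | mixed anhydride of 34 and 2,4,6-trichlorobenzoic acid | O=C(OC(=O)c1c(Cl)cc(Cl)cc1Cl)c1coc(CP(=O)(OCC)OCC)n1 | intermediate
36 | C14'-O ester of 30 with 34 (name as in step 19) | CCOC(=O)c1coc(C[C@@H](OC)/C=C\C=C/C=C\C[C@@H](OC(=O)c2coc(CP(=O)(OCC)OCC)n2)C(C)(C)[C@@H](O[Si](CC)(CC)CC)/C=C/C)n1 | intermediate
37 | lithium salt of 36 deprotonated at the P–CH2 carbon | CCOC(=O)c1coc(C[C@@H](OC)/C=C\C=C/C=C\C[C@@H](OC(=O)c2coc([CH-]P(=O)(OCC)OCC)n2)C(C)(C)[C@@H](O[Si](CC)(CC)CC)/C=C/C)n1.[Li+] | intermediate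
38 | seco ethyl ester (5E,7E,9S,10R,11Z,14S,16S / 6'R,7'Z,9'Z,11'Z,14'R,16'S; free C14–OH, both C16 oxygens as TES ethers) | CCOC(=O)c1coc(C[C@@H](OC)/C=C\C=C/C=C\C[C@@H](OC(=O)c2coc(/C=C/C=C/[C@@H]3O[C@@H]3/C=C\C[C@H](O)C(C)(C)[C@@H](O[Si](CC)(CC)CC)/C=C/C)n2)C(C)(C)[C@@H](O[Si](CC)(CC)CC)/C=C/C)n1 | intermediate
39 | seco acid (38 with CO2H) | OC(=O)c1coc(C[C@@H](OC)/C=C\C=C/C=C\C[C@@H](OC(=O)c2coc(/C=C/C=C/[C@@H]3O[C@@H]3/C=C\C[C@H](O)C(C)(C)[C@@H](O[Si](CC)(CC)CC)/C=C/C)n2)C(C)(C)[C@@H](O[Si](CC)(CC)CC)/C=C/C)n1 | intermediate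
40 | mixed anhydride of 39 and 2,4,6-trichlorobenzoic acid | Clc1cc(Cl)c(C(=O)OC(=O)c2coc(C[C@@H](OC)/C=C\C=C/C=C\C[C@@H](OC(=O)c3coc(/C=C/C=C/[C@@H]4O[C@@H]4/C=C\C[C@H](O)C(C)(C)[C@@H](O[Si](CC)(CC)CC)/C=C/C)n3)C(C)(C)[C@@H](O[Si](CC)(CC)CC)/C=C/C)n2)c(Cl)c1 | intermediate
41 | 16,16'-bis(triethylsilyl) ether of the target | C/C=C/[C@H](O[Si](CC)(CC)CC)C(C)(C)[C@@H]1C/C=C\[C@H]2O[C@H]2/C=C/C=C/c2nc(co2)C(=O)O[C@@H](C(C)(C)[C@@H](O[Si](CC)(CC)CC)/C=C/C)C\C=C/C=C\C=C/[C@H](OC)Cc2nc(co2)C(=O)O1 | intermediate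
42 | CNP0284709.4 | C/C=C/[C@H](O)C(C)(C)[C@@H]1C/C=C\[C@H]2O[C@H]2/C=C/C=C/c2nc(co2)C(=O)O[C@@H](C(C)(C)[C@@H](O)/C=C/C)C\C=C/C=C\C=C/[C@H](OC)Cc2nc(co2)C(=O)O1 | target

**Total step count:** 23.
**Longest linear sequence:** 12 steps (1, 2, 3, 8, 9, 15, 16, 19, 20, 21, 22, 23). The branch 10–14 followed by 15 onward is equally long.

**Three steps most likely to fail**

**Step 5.** The α-chloroallyl species is carbenoid-like and may decompose, the allylic acetal may not tolerate traces of free BF3, and the syn selectivity and ee on this enal are untested. The fallback sets out from 9 and comes back at 14. It forms the same C9–C10 bond with an α-alkoxyallyl anion instead of the α-chloroallyl anion.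
- Allyl methoxymethyl ether is treated with s-BuLi, (−)-Ipc2BOMe and BF3·OEt2 (Brown (Z)-γ-alkoxyallylboration, Si-face attack) and added to 9. This gives the syn product (2E,4R,5R)-1,1-dimethoxy-5-(methoxymethoxy)hepta-2,6-dien-4-ol F1.
- MsCl/Et3N at −20 °C converts the free C9–OH into (2E,4R,5R)-1,1-dimethoxy-5-(methoxymethoxy)hepta-2,6-dien-4-yl methanesulfonate F2.
- Me2BBr at −78 °C followed by aq NaHCO3 removes the MOM group and the acetal together, giving (2E,4R,5R)-5-hydroxy-1-oxohepta-2,6-dien-4-yl methanesulfonate F3.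
- DBU then closes the oxirane by attack of the C10 oxygen on C9. Inversion now occurs at C9, which is why the antipodal borane is used. The product is 14.

**Step 7.** A cis-disubstituted vinyl epoxide that also carries an enal is an untested, allylically branched partner for the cyclometalated ruthenium catalyst. Low conversion or loss of Z-selectivity is possible. The fallback sets out from 8 and comes back at 15. A ring enforces the Z geometry, and the epoxide is built on the side chain with the same reversed-polarity bond formation.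
- Acryloyl chloride/Et3N gives (4S,6S,7E)-5,5-dimethyl-6-(triethylsilyloxy)nona-1,7-dien-4-yl prop-2-enoate F4.
- Ring-closing metathesis with RuCl2(=CHPh)(PCy3)(H2IMes) gives (6S)-6-[(3S,4E)-2-methyl-3-(triethylsilyloxy)hex-4-en-2-yl]-5,6-dihydro-2H-pyran-2-one F5.
- i-Bu2AlH at −78 °C gives the lactol (6S)-6-[(3S,4E)-2-methyl-3-(triethylsilyloxy)hex-4-en-2-yl]-5,6-dihydro-2H-pyran-2-ol F6.
- The open (Z)-hydroxy-enal form of the lactol is trapped by the enantiomeric (Z)-γ-chloroallylborane, made from 10, LiN(c-C6H11)2, (−)-Ipc2BOMe and BF3·OEt2 (3 equiv). This gives (3R,4R,5Z,8S,10S,11E)-3-chloro-9,9-dimethyl-10-(triethylsilyloxy)trideca-1,5,11-triene-4,8-diol F7.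
- DBU closes it to (1Z,4S,6S,7E)-1-[(2R,3S)-3-ethenyloxiran-2-yl]-5,5-dimethyl-6-(triethylsilyloxy)nona-1,7-dien-4-ol F8.
- E-selective cross-metathesis of the terminal vinyl group with 1, catalysed by RuCl2(=CH-C6H4-2-OiPr)(H2IMes), delivers 15.

**Step 8.** Allenyl pinacol boronates react slowly with an α-quaternary aldehyde, and the catalyst must impose the 1,3-syn product. The fallback sets out from 5 and comes back at 17. It replaces the propargyl nucleophile with a homoenolate equivalent.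
- Allyl N,N-diisopropylcarbamate is lithiated (s-BuLi, TMEDA, Et2O, −78 °C), transmetalated with Ti(OiPr)4 and added to 5 (Hoppe homoaldol reaction, γ-attack through a chair transition state).
- This gives the Z-enol carbamates (1Z,4R,6S,7E)-4-hydroxy-5,5-dimethyl-6-(triethylsilyloxy)nona-1,7-dien-1-yl N,N-diisopropylcarbamate F9 and its epimer (1Z,4S,6S,7E)-4-hydroxy-5,5-dimethyl-6-(triethylsilyloxy)nona-1,7-dien-1-yl N,N-diisopropylcarbamate F10, which are separated by chromatography.
- F9 is treated with t-BuLi (3.5 equiv, THF, −78 to −40 °C). Vinylic lithiation, loss of lithium carbamate and a 1,2-hydride shift give the terminal alkyne 17.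

**Further compounds**
F1 | step 5 | (2E,4R,5R)-1,1-dimethoxy-5-(methoxymethoxy)hepta-2,6-dien-4-ol | C=C[C@@H](OCOC)[C@H](O)/C=C/C(OC)OC
F2 | step 5 | (2E,4R,5R)-1,1-dimethoxy-5-(methoxymethoxy)hepta-2,6-dien-4-yl methanesulfonate | C=C[C@@H](OCOC)[C@H](OS(C)(=O)=O)/C=C/C(OC)OC
F3 | step 5 | (2E,4R,5R)-5-hydroxy-1-oxohepta-2,6-dien-4-yl methanesulfonate | C=C[C@@H](O)[C@H](OS(C)(=O)=O)/C=C/C=O
F4 | step 7 | (4S,6S,7E)-5,5-dimethyl-6-(triethylsilyloxy)nona-1,7-dien-4-yl prop-2-enoate | C/C=C/[C@H](O[Si](CC)(CC)CC)C(C)(C)[C@@H](OC(=O)C=C)CC=C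
F5 | step 7 | (6S)-6-[(3S,4E)-2-methyl-3-(triethylsilyloxy)hex-4-en-2-yl]-5,6-dihydro-2H-pyran-2-one | C/C=C/[C@H](O[Si](CC)(CC)CC)C(C)(C)[C@@H]1CC=CC(=O)O1
F6 | step 7 | (6S)-6-[(3S,4E)-2-methyl-3-(triethylsilyloxy)hex-4-en-2-yl]-5,6-dihydro-2H-pyran-2-ol (anomers) | C/C=C/[C@H](O[Si](CC)(CC)CC)C(C)(C)[C@@H]1CC=CC(O)O1
F7 | step 7 | (3R,4R,5Z,8S,10S,11E)-3-chloro-9,9-dimethyl-10-(triethylsilyloxy)trideca-1,5,11-triene-4,8-diol | C=C[C@@H](Cl)[C@H](O)/C=C\C[C@H](O)C(C)(C)[C@@H](O[Si](CC)(CC)CC)/C=C/C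
F8 | step 7 | (1Z,4S,6S,7E)-1-[(2R,3S)-3-ethenyloxiran-2-yl]-5,5-dimethyl-6-(triethylsilyloxy)nona-1,7-dien-4-ol | C=C[C@@H]1O[C@@H]1/C=C\C[C@H](O)C(C)(C)[C@@H](O[Si](CC)(CC)CC)/C=C/C
F9 | step 8 | (1Z,4R,6S,7E)-4-hydroxy-5,5-dimethyl-6-(triethylsilyloxy)nona-1,7-dien-1-yl N,N-diisopropylcarbamate | CC(C)N(C(C)C)C(=O)O/C=C\C[C@@H](O)C(C)(C)[C@@H](O[Si](CC)(CC)CC)/C=C/C
F10 | step 8 | (1Z,4S,6S,7E)-4-hydroxy-5,5-dimethyl-6-(triethylsilyloxy)nona-1,7-dien-1-yl N,N-diisopropylcarbamate | CC(C)N(C(C)C)C(=O)O/C=C\C[C@H](O)C(C)(C)[C@@H](O[Si](CC)(CC)CC)/C=C/C
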